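**Plan**
- Cuts: the α-methylene-γ-butyrolactone ring at O–C8 and at C11–C12, so that its O–C12(=O) unit is one molecule of CO2. Behind that, C8–Cl/C9–OH goes back to a C8=C9 alkene, the C6 angelate to a C6 ketone, and C7–C11, C5–C4 and C10–vinyl to conjugate additions on a 4-silyloxycyclohexenone.
- Forward: the carbocycle is bought as enone 1. C5/C10 are set by cuprate addition–aldol, the enone is regenerated, a C7 acetyl is added by a second cuprate, the C9 ketone is erased to the C8=C9 alkene, C6 is inverted and acylated, the epoxide is opened to a chlorohydrin, and the lactone ring is closed last.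
- Stereochemistry: the C6 silyl ether of (S)-1 directs C5 (anti) and, through C5, C10 (anti). C7 is equilibrated to the equatorial acetyl. C6 is then inverted by oxidation and hydride attack anti to the axial C10 methyl. C9 and C8 come from α-epoxidation and trans-diaxial chloride opening, and C8 is inverted in the key step.
- Enabling feature: in the lactone ring the O–C8 bond is anti to C7–C11 (trans fusion) and C12 sits on the vinylic carbon C11. An axial C8 chloride cis to a C11 alkenyl triflate therefore lets a reductive carboxylation (C11 and CO2, both electrophiles, joined under cobalt/manganese reduction) be followed by SN2 ring closure with inversion.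

Key step: step 17

Remark: locants are those of the elemane skeleton (C10 quaternary carbon, C9 carbinol, C8 lactone O–CH, C7 ring-fusion CH bearing C11, C6 angelate carbon, C5 carbon bearing the propenal unit; C11/C12/C13 lactone α-carbon, carbonyl and exocyclic methylene); β is the ring face of the C10 methyl.
Assumption: enone 1, bromo acetal 4 and angelic anhydride 25 are taken as catalogue compounds.

Step 1
Reactants: 1 (S)-4-(tert-butyldimethylsilyloxy)cyclohex-2-en-1-one
Product: 2 (S)-4-(tert-butyldimethylsilyloxy)-2-iodocyclohex-2-en-1-one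
Conditions: I2, pyridine, CH2Cl2, 0 → 25 °C
Reagents that add atoms: iodine, II
Why: α-iodination of the enone by pyridine conjugate addition, iodination and elimination should give the 2-iodoenone without touching the C6 stereocenter.

Step 2
Reactants: 2 (S)-4-(tert-butyldimethylsilyloxy)-2-iodocyclohex-2-en-1-one
Product: 3 (S)-4-(tert-butyldimethylsilyloxy)-2-methylcyclohex-2-en-1-one
Conditions: Me4Sn, PdCl2(PhCN)2 (cat.), AsPh3, CuI (cat.), NMP, 80 °C
Reagents that add atoms: tetramethyltin, C[Sn](C)(C)C
Why: Stille coupling of an α-iodoenone should transfer methyl under neutral conditions that spare the γ-silyloxy enone from elimination and aromatisation.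

Step 3
Reactants: 3 (S)-4-(tert-butyldimethylsilyloxy)-2-methylcyclohex-2-en-1-one; 4 2-bromo-3,3-diethoxyprop-1-ene; 5 acetaldehyde
Product: 9 C9 ketone with 10β-methyl 10α-(1-hydroxyethyl) 5β-(3,3-diethoxyprop-1-en-2-yl) 6α-OTBS (both carbinol epimers), via alkenyllithium 6 (not isolated), via diorganocuprate 7 (not isolated), via lithium enolate 8 (not isolated)
Conditions: 4, t-BuLi (2 equiv per 4), Et2O, −78 °C; CuI (0.5 equiv per 6), −78 → −40 °C; 3, −78 → −30 °C; then 5, −78 °C; aq. NH4Cl
Reagents that add atoms: none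
Why: the cuprate should add to C5 anti to the adjacent C6 silyl ether (4-substituted cyclohexenone rule) and the tetrasubstituted enolate should be hydroxyalkylated at C10 anti to the new C5 group (tandem conjugate addition–aldol), which sets C5 and the quaternary C10; the carbinol configuration is lost in step 4.

Step 4
Reactants: 9 aldol (carbinol epimers)
Product: 10 C9 ketone with 10β-methyl 10α-vinyl 5β-(3,3-diethoxyprop-1-en-2-yl) 6α-OTBS
Conditions: Ph2S[OC(CF3)2Ph]2, CH2Cl2, 0 → 25 °C
Reagents that add atoms: none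
Why: sulfurane dehydration of the secondary alcohol under neutral conditions can eliminate only towards the methyl group (C10 is quaternary), so both carbinol epimers should converge on the vinyl group without retro-aldol cleavage.

Step 5
Reactants: 10 vinyl ketone
Product: 11 C7=C8 enone (C9 ketone) with 10β-methyl 10α-vinyl 5β-(3,3-diethoxyprop-1-en-2-yl) 6α-OTBS
Conditions: IBX (2-iodoxybenzoic acid), DMSO/toluene, 70 °C
Reagents that add atoms: none
Why: IBX dehydrogenation of the ketone can occur only towards C8 (C10 has no hydrogen) and cannot over-oxidise to a dienone.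

Step 6
Reactants: 11 C7=C8 enone; 12 ethoxyethene
Product: 16 C9 enol triflate (C8=C9) carrying a 1-ethoxyvinyl group at C7 (C7 epimers), via 1-ethoxyvinyllithium 13 (not isolated), via diorganocuprate 14 (not isolated), via lithium enolate 15 (not isolated)
Conditions: 12, t-BuLi, THF, −78 → 0 °C; CuI, −78 °C; 11, −78 → −40 °C; then N-(5-chloropyridin-2-yl)triflimide, −78 → 0 °C
Reagents that add atoms: N-(5-chloropyridin-2-yl)-1,1,1-trifluoro-N-(trifluoromethylsulfonyl)methanesulfonamide, O=S(=O)(N(c1ccc(Cl)cn1)S(=O)(=O)C(F)(F)F)C(F)(F)F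
Why: the 1-ethoxyvinyl cuprate (an acyl anion equivalent) should add to C7 and O-sulfonylation of the regiodefined enolate fixes the future C8=C9 position; the C7 configuration is deliberately left open because the anti-to-C6 and anti-to-C5 preferences conflict here.

Step 7
Reactants: 16 enol triflate with 7-(1-ethoxyvinyl) (C7 epimers)
Product: 18 C9 enol triflate with 7β-acetyl, via methyl ketone epimers 17 (not isolated)
Conditions: (CO2H)2 (cat.), THF/H2O, 0 °C; then DBU (cat.), CH2Cl2, 25 °C
Reagents that add atoms: water, O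
Why: the enol ether should hydrolyse far faster than the diethyl acetal, and base equilibration α to the new ketone should funnel both C7 epimers into the equatorial 7β-acetyl isomer (trans to C6–O, cis to the C5 group), conjugation into the ring being blocked by the triflate on C9.

Step 8
Reactants: 18 7β-acetyl enol triflate
Product: 19 C8=C9 alkene with 7β-acetyl 6α-OTBS
Conditions: Pd(PPh3)4 (cat.), n-Bu3SnH, LiCl, THF, 50 °C
Reagents that add atoms: none
Why: palladium-catalysed hydride reduction of the alkenyl triflate should give the alkene under neutral conditions that keep the β,γ-unsaturated ketone out of conjugation and leave C7 untouched.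

Step 9
Reactants: 19 7β-acetyl alkene
Product: 21 C8=C9 alkene with 7β-[1-(trifluoromethylsulfonyloxy)vinyl] 6α-OTBS, via potassium enolate 20 (not isolated)
Conditions: KN(SiMe3)2, THF, −78 °C; N-(5-chloropyridin-2-yl)triflimide, −78 °C
Reagents that add atoms: N-(5-chloropyridin-2-yl)-1,1,1-trifluoro-N-(trifluoromethylsulfonyl)methanesulfonamide, O=S(=O)(N(c1ccc(Cl)cn1)S(=O)(=O)C(F)(F)F)C(F)(F)F
Why: kinetic deprotonation of the methyl ketone by a bulky amide should occur at the methyl group and not at the hindered C7 methine, and O-sulfonylation then gives the 1,1-disubstituted alkenyl triflate that carries C11 and C13.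

Step 10
Reactants: 21 alkenyl triflate with 6α-OTBS
Product: 22 6α-alcohol
Conditions: n-Bu4NF, AcOH, THF, 0 → 25 °C
Reagents that add atoms: none
Why: buffered fluoride desilylation should free the C6 hydroxyl without attacking the alkenyl triflate or the acetal.

Step 11
Reactants: 22 6α-alcohol
Product: 23 C6 ketone
Conditions: DMP (1,1,1-triacetoxy-1,1-dihydro-1,2-benziodoxol-3(1H)-one), pyridine, CH2Cl2, 0 °C
Reagents that add atoms: none
Why: buffered periodinane oxidation is neutral enough to deliver the doubly β,γ-unsaturated ketone, which is used at once.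

Step 12
Reactants: 23 C6 ketone
Product: 24 6β-alcohol
Conditions: LiBH(s-Bu)3, THF, −78 °C
Reagents that add atoms: none
Why: the bulky hydride should attack C6 from the α face, anti to the pseudoaxial C10 methyl and between two equatorial neighbours, giving the axial 6β-alcohol that is cis to the C5 and C7 substituents.

Step 13
Reactants: 24 6β-alcohol; 25 (Z)-2-methylbut-2-enoic anhydride
Product: 27 6β-angelate, via lithium alkoxide 26 (not isolated)
Conditions: LiN(SiMe3)2, THF, −78 °C; then 25, −78 → 0 °C
Reagents that add atoms: none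
Why: acylation of the preformed alkoxide with the anhydride at low temperature should esterify the hindered axial alcohol without the Z to E isomerisation that acid chlorides or nucleophilic catalysts cause; no other hydroxyl is present at this stage.

Step 14
Reactants: 27 6β-angelate
Product: 28 8α,9α-epoxide
Conditions: m-CPBA, CH2Cl2, 0 °C
Reagents that add atoms: 3-chloroperbenzoic acid, O=C(OO)c1cccc(Cl)c1
Why: the ring alkene is the only electron-rich disubstituted alkene (the others are monosubstituted or deactivated by acetal, triflate or ester), and the peracid should approach anti to the axial C10 methyl and the axial C6 ester, giving the α-epoxide.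

Step 15
Reactants: 28 8α,9α-epoxide
Product: 29 8β-chloro-9α-hydroxy compound
Conditions: LiCl, AcOH, THF, 25 → 40 °C
Reagents that add atoms: lithium chloride, [Li+].[Cl-]
Why: buffered chloride opening should follow the trans-diaxial course at C8 (C9 is neopentyl), placing chloride 8β and the hydroxyl 9α while the acetal survives; attack at a carbon flanked by two syn-axial groups has analogy in 2α,3α-epoxides of 4,4-dimethyl steroids.

Step 16
Reactants: 29 chlorohydrin
Product: 30 9α-triethylsilyl ether of the 8β-chloride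
Conditions: Et3SiCl, imidazole, DMF, 25 °C
Reagents that add atoms: chlorotriethylsilane, CC[Si](Cl)(CC)CC
Why: silylation of the C9 hydroxyl removes the routes to epoxide re-closure and to a cyclic carbonate under CO2 in the next step.

Step 17
Reactants: 30 alkenyl triflate with 8β-chloride; 31 carbon dioxide
Product: 33 trans-fused α-methylene-γ-butyrolactone with 9α-OSiEt3 6β-angelate and diethyl acetal, via manganese carboxylate 32 (not isolated)
Conditions: CoI2(2,9-dimethyl-1,10-phenanthroline) (cat.), Mn powder, CO2 (1 atm), DMA, 25 °C; then Ar, Cs2CO3, 80 °C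
Reagents that add atoms: none
Why: low-valent cobalt generated by manganese should insert into the C11–OTf bond and, after further reduction, add to CO2, so that two electrophilic carbons are joined as the C11–C12 bond of carboxylate 32 (closest known type: cobalt- or nickel-catalysed reductive carboxylation of alkenyl triflates with CO2). Exchange to the cesium salt should then let the carboxylate oxygen displace the axial C8 chloride, the known O-alkylation of a cesium carboxylate by an alkyl halide run intramolecularly. The lactone ring closes 5-exo-tet. C8 is the only new stereocenter and is set by inversion of the C–Cl bond made in step 15; because chloride and C11 are cis, the ring fusion comes out trans. The catalyst must leave the secondary chloride, the angelate and the other alkenes alone (unactivated alkyl chlorides are inert to it), and the silyl ether keeps O9 from competing. The alkenylcobalt carbon itself cannot displace the chloride, since that would need a trans-fused cyclopropane.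

Step 18
Reactants: 33 protected lactone
Product: 34 CNP0277836.2
Conditions: 1 M HCl, THF, 0 → 25 °C
Reagents that add atoms: water, O
Why: dilute aqueous acid should cleave the triethylsilyl ether and hydrolyse the conjugated diethyl acetal to the 2-substituted propenal without affecting the lactone or the angelate.

**Compound list**
1 | (S)-4-(tert-butyldimethylsilyloxy)cyclohex-2-en-1-one | O=C1C=C[C@@H](O[Si](C)(C)C(C)(C)C)CC1 | starting material
2 | (S)-4-(tert-butyldimethylsilyloxy)-2-iodocyclohex-2-en-1-one | O=C1C(I)=C[C@@H](O[Si](C)(C)C(C)(C)C)CC1 | intermediate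
3 | (S)-4-(tert-butyldimethylsilyloxy)-2-methylcyclohex-2-en-1-one | O=C1C(C)=C[C@@H](O[Si](C)(C)C(C)(C)C)CC1 | intermediate
4 | 2-bromo-3,3-diethoxyprop-1-ene | C=C(Br)C(OCC)OCC | starting material
5 | acetaldehyde | CC=O | starting material
6 | (3,3-diethoxyprop-1-en-2-yl)lithium | [Li]C(=C)C(OCC)OCC | intermediate
7 | lithium bis(3,3-diethoxyprop-1-en-2-yl)cuprate | [Li+].CCOC(OCC)C(=C)[Cu-]C(=C)C(OCC)OCC | intermediate
8 | lithium C9 enolate (C9=C10) with 5β-(3,3-diethoxyprop-1-en-2-yl) and 6α-OTBS | [Li+].[O-]C1=C(C)[C@H](C(=C)C(OCC)OCC)[C@@H](O[Si](C)(C)C(C)(C)C)CC1 | intermediate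
9 | C9 ketone, 10β-methyl, 10α-(1-hydroxyethyl), 5β-(3,3-diethoxyprop-1-en-2-yl), 6α-OTBS (carbinol epimers) | CC(O)[C@]1(C)C(=O)CC[C@H](O[Si](C)(C)C(C)(C)C)[C@H]1C(=C)C(OCC)OCC | intermediate
10 | C9 ketone, 10β-methyl, 10α-vinyl, 5β-(3,3-diethoxyprop-1-en-2-yl), 6α-OTBS | C=C[C@]1(C)C(=O)CC[C@H](O[Si](C)(C)C(C)(C)C)[C@H]1C(=C)C(OCC)OCC | intermediate
11 | C7=C8 enone of 10 | C=C[C@]1(C)C(=O)C=C[C@H](O[Si](C)(C)C(C)(C)C)[C@H]1C(=C)C(OCC)OCC | intermediate
12 | ethoxyethene | C=COCC | starting material
13 | (1-ethoxyvinyl)lithium | [Li]C(=C)OCC | intermediate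
14 | lithium bis(1-ethoxyvinyl)cuprate | [Li+].CCOC(=C)[Cu-]C(=C)OCC | intermediate
15 | lithium C9 enolate (C8=C9) with 7-(1-ethoxyvinyl) (C7 epimers) | [Li+].C=C[C@]1(C)C([O-])=CC(C(=C)OCC)[C@H](O[Si](C)(C)C(C)(C)C)[C@H]1C(=C)C(OCC)OCC | intermediate
16 | C9 enol triflate with 7-(1-ethoxyvinyl) (C7 epimers) | C=C[C@]1(C)C(OS(=O)(=O)C(F)(F)F)=CC(C(=C)OCC)[C@H](O[Si](C)(C)C(C)(C)C)[C@H]1C(=C)C(OCC)OCC | intermediate
17 | C9 enol triflate with 7-acetyl (C7 epimers) | C=C[C@]1(C)C(OS(=O)(=O)C(F)(F)F)=CC(C(C)=O)[C@H](O[Si](C)(C)C(C)(C)C)[C@H]1C(=C)C(OCC)OCC | intermediate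
18 | C9 enol triflate with 7β-acetyl | C=C[C@]1(C)C(OS(=O)(=O)C(F)(F)F)=C[C@@H](C(C)=O)[C@H](O[Si](C)(C)C(C)(C)C)[C@H]1C(=C)C(OCC)OCC | intermediate
19 | C8=C9 alkene with 7β-acetyl, 6α-OTBS | C=C[C@]1(C)C=C[C@@H](C(C)=O)[C@H](O[Si](C)(C)C(C)(C)C)[C@H]1C(=C)C(OCC)OCC | intermediate
20 | potassium enolate of 19 (C11=C13) | [K+].C=C[C@]1(C)C=C[C@@H](C(=C)[O-])[C@H](O[Si](C)(C)C(C)(C)C)[C@H]1C(=C)C(OCC)OCC | intermediate
21 | C8=C9 alkene with 7β-[1-(triflyloxy)vinyl], 6α-OTBS | C=C[C@]1(C)C=C[C@@H](C(=C)OS(=O)(=O)C(F)(F)F)[C@H](O[Si](C)(C)C(C)(C)C)[C@H]1C(=C)C(OCC)OCC | intermediate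
22 | 6α-alcohol of 21 | C=C[C@]1(C)C=C[C@@H](C(=C)OS(=O)(=O)C(F)(F)F)[C@H](O)[C@H]1C(=C)C(OCC)OCC | intermediate
23 | C6 ketone | C=C[C@]1(C)C=C[C@@H](C(=C)OS(=O)(=O)C(F)(F)F)C(=O)[C@H]1C(=C)C(OCC)OCC | intermediate
24 | 6β-alcohol | C=C[C@]1(C)C=C[C@@H](C(=C)OS(=O)(=O)C(F)(F)F)[C@@H](O)[C@H]1C(=C)C(OCC)OCC | intermediate
25 | (Z)-2-methylbut-2-enoic anhydride (angelic anhydride) | C/C=C(/C)C(=O)OC(=O)/C(C)=C\C | starting material
26 | lithium 6β-alkoxide of 24 | [Li+].C=C[C@]1(C)C=C[C@@H](C(=C)OS(=O)(=O)C(F)(F)F)[C@@H]([O-])[C@H]1C(=C)C(OCC)OCC | intermediate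
27 | 6β-angelate | C=C[C@]1(C)C=C[C@@H](C(=C)OS(=O)(=O)C(F)(F)F)[C@@H](OC(=O)/C(C)=C\C)[C@H]1C(=C)C(OCC)OCC | intermediate
28 | 8α,9α-epoxide | C=C[C@]1(C)[C@@H]2O[C@@H]2[C@@H](C(=C)OS(=O)(=O)C(F)(F)F)[C@@H](OC(=O)/C(C)=C\C)[C@H]1C(=C)C(OCC)OCC | intermediate
29 | 8β-chloro-9α-hydroxy compound | C=C[C@]1(C)[C@H](O)[C@@H](Cl)[C@@H](C(=C)OS(=O)(=O)C(F)(F)F)[C@@H](OC(=O)/C(C)=C\C)[C@H]1C(=C)C(OCC)OCC | intermediate
30 | 8β-chloro-9α-triethylsilyloxy compound | C=C[C@]1(C)[C@H](O[Si](CC)(CC)CC)[C@@H](Cl)[C@@H](C(=C)OS(=O)(=O)C(F)(F)F)[C@@H](OC(=O)/C(C)=C\C)[C@H]1C(=C)C(OCC)OCC | intermediate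
31 | carbon dioxide | O=C=O | starting material
32 | manganese C12 carboxylate of 30 (triflate counter-ion) | C=C[C@]1(C)[C@H](O[Si](CC)(CC)CC)[C@@H](Cl)[C@@H](C(=C)C(=O)[O-])[C@@H](OC(=O)/C(C)=C\C)[C@H]1C(=C)C(OCC)OCC.[Mn+2].[O-]S(=O)(=O)C(F)(F)F | intermediate
33 | trans-fused α-methylene lactone, 9α-OSiEt3, 6β-angelate, diethyl acetal | C=C[C@]1(C)[C@H](O[Si](CC)(CC)CC)[C@@H]2OC(=O)C(=C)[C@H]2[C@@H](OC(=O)/C(C)=C\C)[C@H]1C(=C)C(OCC)OCC | intermediate
34 | CNP0277836.2 | C=C[C@]1(C)[C@H](O)[C@@H]2OC(=O)C(=C)[C@H]2[C@@H](OC(=O)/C(C)=C\C)[C@H]1C(=C)C=O | target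

**Count**
Total steps: 18. Longest linear sequence: 18 steps (from 1).

**Steps most likely to fail**

Step 17. The carboxylation may stall or end in protonation of the alkenyl–metal species, and the hindered axial chloride may be displaced too slowly or suffer elimination. Fallback: setting out from 30, palladium-catalysed hydroxycarbonylation of the alkenyl triflate (Pd(OAc)2, dppf, CO 1 atm, KOAc, DMF/H2O, 60 °C) should give the isolated acrylic acid F1. Treating F1 with Cs2CO3 in DMF at 80 °C should close the lactone by the same SN2 inversion, coming back to the route at 33.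

Step 7. Equilibration at C7 may be incomplete, or the C7 enolate may expel the C6 silanolate (β-elimination) before it is reprotonated. Fallback: setting out from 11, the C7 substituent is delivered suprafacially from the C9 oxygen instead. Luche reduction (NaBH4, CeCl3, MeOH) should give the 9β-allylic alcohol F2, hydride entering anti to the pseudoaxial methyl. Etherification (KH, Bu3SnCH2I, THF) gives the stannylmethyl ether F3. Tin–lithium exchange (n-BuLi, THF, −78 °C) triggers a Wittig–Still rearrangement that places a hydroxymethyl group on the β face of C7 and the alkene at C8=C9, giving F4. Oxidation with the periodinane of step 11 gives the aldehyde F5, Seyferth–Gilbert homologation with the Ohira–Bestmann reagent (K2CO3, MeOH) gives the 7β-alkyne F6, and (Ph3P)AuNTf2-catalysed hydration (MeOH/H2O) returns to the route at 19.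

Step 3. The hindered cuprate may add sluggishly to the trisubstituted enone, the tetrasubstituted enolate may be protonated instead of undergoing aldol addition, and the aldol may revert. Fallback: setting out from 3, the same cuprate is added in the presence of Me3SiCl and the trimethylsilyl enol ether F7 is isolated. MeLi regenerates the lithium enolate, which adds to phenyl vinyl sulfoxide (a vinyl cation equivalent) anti to the C5 group to give the sulfoxide F8. Thermolysis (toluene, CaCO3, 110 °C) eliminates benzenesulfenic acid and comes back to the route at 10, bypassing 9.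

**Further compounds**
F1 | step 17 | acrylic acid from 30 (8β-chloro, 9α-OSiEt3, C11 carboxylic acid) | C=C[C@]1(C)[C@H](O[Si](CC)(CC)CC)[C@@H](Cl)[C@@H](C(=C)C(=O)O)[C@@H](OC(=O)/C(C)=C\C)[C@H]1C(=C)C(OCC)OCC
F2 | step 7 | 9β-allylic alcohol from 11 | C=C[C@]1(C)[C@@H](O)C=C[C@H](O[Si](C)(C)C(C)(C)C)[C@H]1C(=C)C(OCC)OCC
F3 | step 7 | 9β-(tributylstannylmethyl) ether | C=C[C@]1(C)[C@@H](OC[Sn](CCCC)(CCCC)CCCC)C=C[C@H](O[Si](C)(C)C(C)(C)C)[C@H]1C(=C)C(OCC)OCC
F4 | step 7 | C8=C9 alkene with 7β-hydroxymethyl | C=C[C@]1(C)C=C[C@@H](CO)[C@H](O[Si](C)(C)C(C)(C)C)[C@H]1C(=C)C(OCC)OCC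
F5 | step 7 | C8=C9 alkene with 7β-formyl | C=C[C@]1(C)C=C[C@@H](C=O)[C@H](O[Si](C)(C)C(C)(C)C)[C@H]1C(=C)C(OCC)OCC
F6 | step 7 | C8=C9 alkene with 7β-ethynyl | C=C[C@]1(C)C=C[C@@H](C#C)[C@H](O[Si](C)(C)C(C)(C)C)[C@H]1C(=C)C(OCC)OCC
F7 | step 3 | trimethylsilyl enol ether (C9=C10) with 5β-(3,3-diethoxyprop-1-en-2-yl), 6α-OTBS | C[Si](C)(C)OC1=C(C)[C@H](C(=C)C(OCC)OCC)[C@@H](O[Si](C)(C)C(C)(C)C)CC1
F8 | step 3 | C9 ketone with 10α-[2-(phenylsulfinyl)ethyl], 10β-methyl (sulfoxide epimers) | O=S(CC[C@]1(C)C(=O)CC[C@H](O[Si](C)(C)C(C)(C)C)[C@H]1C(=C)C(OCC)OCC)c1ccccc1
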